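**Plan**

1. Retrosynthesis: the side-chain diene is cut to a terminal alkyne plus ethene (C13=C16, C14=C15), the acetate to the C18 alcohol, and the stereocentres C5, C6, C8, C9 to two ring-B alkenes (C5=C6, C8=C9) that are hydroborated together.
2. Ring A is then opened at C3–C4 by a retro ester-enolate Claisen step: C18 is raised to the carboxyl level and tied as a δ-lactone to an oxygen on C1, and C2=C3 becomes a vinyl group on C1. The lactone C4=C5 bond is cut by a Horner–Wadsworth–Emmons step, C1–C10 by an aldol and C9–C11 by a Stork–Danheiser addition.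
3. Enabling feature: the quaternary C4 carries a one-carbon oxygenated branch (C18) and is separated from C1 by the unfunctionalised C3–C2 unit, while C5 and C10 of ring B hold C4 and C1 in a 1,4 relationship. This is the pattern of a vinyl δ-lactone that can rearrange into a cyclohexene carboxylic acid.
4. Forward order: ring B (from a commercial cyclohexenone), then the fused δ-lactone, then ring A by the ring-closing Ireland–Claisen rearrangement, then reduction and hydroboration of the ring alkenes, then the diene. The helpers are removed on the way: the lactone ring in the rearrangement itself, the C1=C2 bond in step 9, the carboxyl level in step 10.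
5. Stereochemistry: C1 from (R)-glyceraldehyde acetonide (Felkin–Anh), C10 from the closed aldol transition state relative to C1, C4 by [3,3] chirality transfer from C1, and C5/C6/C8/C9 by syn hydroboration on the face opposite the C10 methyl group.

Key step: step 8

Assumption: atoms are numbered as in labdanes (C1–C20) in all intermediates, and 2-(diethoxyphosphoryl)propanoic acid 10 is taken to be a commercial reagent.

**Route**

Step 1
Reactants: 1 3-ethoxy-2-methylcyclohex-2-en-1-one
Product: 2 3-ethoxy-2,6-dimethylcyclohex-2-en-1-one (racemic)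
Conditions: LiN(iPr)2, THF, −78 °C; MeI, −78 → 0 °C
Reagents that add atoms: iodomethane, CI
Why: Kinetic deprotonation of the vinylogous ester occurs at the only enolisable position next to the carbonyl (the future C8) and methylation of that enolate (first half of a Stork–Danheiser sequence) installs the future C17 methyl; the new stereocentre is racemic and is planarised again in step 3.

Step 2
Reactants: 2 3-ethoxy-2,6-dimethylcyclohex-2-en-1-one; 3 2-(2-bromoethyl)-1,3-dioxolane
Product: 6 3-[2-(1,3-dioxolan-2-yl)ethyl]-2,4-dimethylcyclohex-2-en-1-one (racemic), via Grignard reagent 4 (not isolated), via tertiary allylic alcohol 5 (not isolated)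
Conditions: Mg, THF, 25 °C; 2, 0 °C → rt; 1 M HCl, THF, 0 °C
Reagents that add atoms: water, O
Why: 1,2-Addition of the Grignard reagent to the vinylogous ester carbonyl followed by mild acid hydrolysis and dehydration of the β-hydroxy enol ether (Stork–Danheiser alkylative carbonyl transposition) should give the transposed enone carrying the C11–C13 chain, the aldehyde ethylene acetal being far less labile than the ionisable tertiary allylic alcohol; C8 stays racemic and is planarised in step 3.

Step 3
Reactants: 6 3-[2-(1,3-dioxolan-2-yl)ethyl]-2,4-dimethylcyclohex-2-en-1-one; 7 (R)-2,2-dimethyl-1,3-dioxolane-4-carbaldehyde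
Product: 9 (2R)-2-{(S)-[(4R)-2,2-dimethyl-1,3-dioxolan-4-yl](hydroxy)methyl}-3-[2-(1,3-dioxolan-2-yl)ethyl]-2,4-dimethylcyclohex-3-en-1-one, via lithium dienolate 8 (not isolated)
Conditions: LiN(SiMe3)2 (0.95 equiv), THF, 0 °C → rt; −78 °C, 7; AcOH, −78 °C
Reagents that add atoms: none
Why: Under equilibrating conditions the fully substituted, linearly conjugated ring dienolate 8 should be the resting enolate, lithium dienolates add to aldehydes at the α-carbon (here C10) through a closed Zimmerman–Traxler chair that places the C10 methyl (cis to OLi) syn to the new hydroxyl, and Felkin–Anh attack anti to the α-oxygen of 7 sets C1 as S and with it C10 as R (aldol addition with 1,2-induction from the chiral-pool aldehyde).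

Step 4
Reactants: 9 aldol adduct; 10 2-(diethoxyphosphoryl)propanoic acid
Product: 11 2-(diethoxyphosphoryl)propanoate ester of 9 at the C1 hydroxyl (epimers at the phosphonate carbon)
Conditions: DCC, DMAP (cat.), CH2Cl2, 0 °C → rt
Reagents that add atoms: none
Why: Steglich esterification acylates the hindered secondary C1 hydroxyl under neutral conditions that avoid retro-aldol cleavage, and no stereocentre of the skeleton is touched.

Step 5
Reactants: 11 phosphonate ester
Product: 12 (1S,8aS)-1-[(4R)-2,2-dimethyl-1,3-dioxolan-4-yl]-8-[2-(1,3-dioxolan-2-yl)ethyl]-4,7,8a-trimethyl-1,5,6,8a-tetrahydro-3H-isochromen-3-one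
Conditions: NaH, THF, 0 → 60 °C
Reagents that add atoms: none
Why: Intramolecular Horner–Wadsworth–Emmons olefination of the phosphonate anion onto the C5 ketone closes the six-membered α-methyl-α,β-unsaturated lactone with the C4=C5 geometry fixed by the ring, and the ketone cannot enolise towards the quaternary C10, so C1 and C10 are not at risk.

Step 6
Reactants: 12 acetonide lactone
Product: 13 (1S,8aS)-1-[(1R)-1,2-dihydroxyethyl]-8-[2-(1,3-dioxolan-2-yl)ethyl]-4,7,8a-trimethyl-1,5,6,8a-tetrahydro-3H-isochromen-3-one
Conditions: ethylene glycol (excess), pyridinium p-toluenesulfonate (cat.), MeCN, 45 °C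
Reagents that add atoms: none
Why: Acid-catalysed transketalisation to an excess of ethylene glycol should strip the isopropylidene ketal (leaving as 2,2-dimethyl-1,3-dioxolane) while the aldehyde acetal, itself an ethylene acetal, only exchanges degenerately, so the 1,2-diol is freed without unmasking C13.

Step 7
Reactants: 13 diol lactone
Product: 14 (1R,8aS)-8-[2-(1,3-dioxolan-2-yl)ethyl]-1-ethenyl-4,7,8a-trimethyl-1,5,6,8a-tetrahydro-3H-isochromen-3-one
Conditions: PPh3, imidazole, I2, toluene, 90 °C
Reagents that add atoms: none
Why: Garegg–Samuelsson olefination converts the terminal vicinal diol through its vicinal diiodide into the C2=C3 vinyl group by reductive elimination, and C1 is not involved and keeps its configuration (vinyl cis to the C10 methyl on the lactone ring).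

Step 8
Reactants: 14 vinyl lactone
Product: 17 (1S,4aS)-5-[2-(1,3-dioxolan-2-yl)ethyl]-1,4a,6-trimethyl-1,2,4a,7-tetrahydronaphthalene-1-carboxylic acid, via silyl ketene acetal 15 (not isolated), via trimethylsilyl ester 16 (not isolated)
Conditions: LiN(iPr)2, Me3SiCl, Et3N, THF, −78 °C → rt; toluene, 120 °C (sealed tube); aq. citric acid, THF, rt
Reagents that add atoms: none
Why: LiN(iPr)2 removes the γ-proton at C6 of the unsaturated lactone (the only position whose deprotonation gives a conjugated enolate), O-silylation gives the cyclic dienyl ketene acetal 15, and on heating the C4=C18(OSi)–O–C1–C2=C3 array undergoes a concerted suprafacial [3,3]-sigmatropic shift that makes the C3–C4 bond, breaks C1–O and leaves silyl ester 16 with a new C1=C2 and a retained C5=C6 double bond. The closest known reaction type is the Ireland–Claisen rearrangement of silyl ketene acetals of lactones that carry a vinyl group on the carbinol carbon (six-membered lactone to six-membered ring, as in the dioxanone-to-dihydropyran version), here combined with the deconjugative enolisation known for α,β-unsaturated esters. Ring A is closed with conservation of ring size: the C18–O bridge between C4 and C1 is exchanged for the C3–C2 bridge through a boat-like, bicyclo[2.2.2]octane-type transition state, the only geometry the tether allows. C4 is the only new stereocentre and is set by chirality transfer from C1: C3 can reach C4 only on the lactone face that carries the vinyl group, which is the face of the C10 methyl, so the C4 methyl ends cis and the carboxyl trans to the C10 methyl, and the ketene acetal geometry is fixed by the ring. The step needs O- rather than C-silylation, bond formation at C4 (α) rather than C6 (γ) and no intermolecular cycloaddition of the diene: a six-atom cyclic array exists only through C4, and the C18=C4–C5=C6 diene is locked s-trans. The flat, doubly unsaturated ring B strains the boat transition state, which is why a higher temperature than for simple lactones is planned.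

Step 9
Reactants: 17 trienyl acid
Product: 18 (1S,4aS)-5-[2-(1,3-dioxolan-2-yl)ethyl]-1,4a,6-trimethyl-1,2,3,4,4a,7-hexahydronaphthalene-1-carboxylic acid
Conditions: 2-nitrobenzenesulfonylhydrazide, Et3N, CH2Cl2, rt
Reagents that add atoms: none
Why: Diimide reduction delivers H2 by a concerted syn transfer that is very sensitive to substitution, so the cis-disubstituted C1=C2 bond should be reduced while the trisubstituted C5=C6 and tetrasubstituted C8=C9 bonds, the acid and the acetal are left untouched, with no metal present to migrate double bonds.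

Step 10
Reactants: 18 dienyl acid
Product: 20 (1S,2S,4R,4aS,5S,8aR)-1-[2-(1,3-dioxolan-2-yl)ethyl]-5-(hydroxymethyl)-2,5,8a-trimethyldecahydronaphthalene-2,4-diol, via tris-boryl adduct 19 (not isolated)
Conditions: BH3·THF (excess), THF, 0 → 45 °C; NaOH, H2O2, 0 °C → rt
Reagents that add atoms: hydrogen peroxide, OO
Why: BH3 reduces the carboxylic acid to the C18 alcohol and adds syn to both ring-B alkenes from the face opposite the axial C10 and C4 methyl groups with boron on the less hindered carbons C6 and C8, so that oxidation with retention (hydroboration–oxidation) should set the trans ring fusion at C5, the equatorial 6-OH, the equatorial tertiary 8-OH and the C9 hydrogen in one operation.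

Step 11
Reactants: 20 triol acetal
Product: 22 8,13-lactol: cyclic hemiacetal between C13 and the 8-oxygen (both C13 epimers), via mixed cyclic acetal 21 (not isolated)
Conditions: 1 M HCl, THF/H2O, rt
Reagents that add atoms: water, O
Why: Acid opens the dioxolane to the C13 oxocarbenium ion, which should be captured by the nearby tertiary 8-hydroxyl in a six-membered ring closure (intramolecular transacetalisation) to give the 2-hydroxyethyl mixed acetal 21; loss of ethylene glycol from 21 and addition of water to the resulting cyclic oxocarbenium ion (acetal hydrolysis) then give the six-membered lactol as the stable closed form, with no stereocentre of the skeleton touched.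

Step 12
Reactants: 22 lactol
Product: 24 (1S,2S,4R,4aS,5S,8aR)-1-(but-3-yn-1-yl)-5-(hydroxymethyl)-2,5,8a-trimethyldecahydronaphthalene-2,4-diol, via hydroxy aldehyde 23 (not isolated)
Conditions: dimethyl (1-diazo-2-oxopropyl)phosphonate, K2CO3, MeOH, 0 °C → rt
Reagents that add atoms: dimethyl (1-diazo-2-oxopropyl)phosphonate, CC(=O)C(=[N+]=[N-])P(=O)(OC)OC
Why: Under the basic methanolic conditions the lactol should open by ring–chain tautomerism to hydroxy aldehyde 23, which is trapped by the diazomethylphosphonate anion generated in the flask and converted into the terminal alkyne (Ohira–Bestmann variant of the Seyferth–Gilbert homologation) under mild carbonate conditions that tolerate the three free hydroxyls.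

Step 13
Reactants: 24 alkynyl triol
Product: 25 [(1S,4aR,5S,6S,8R,8aS)-5-(but-3-yn-1-yl)-6,8-dihydroxy-1,4a,6-trimethyldecahydronaphthalen-1-yl]methyl acetate
Conditions: AcCl, 2,4,6-collidine, CH2Cl2, −78 °C
Reagents that add atoms: acetyl chloride, CC(=O)Cl
Why: Kinetically controlled acylation with acetyl chloride and a hindered pyridine base at low temperature should acetylate the primary C18 hydroxyl in preference to the hindered secondary 6-OH and the tertiary 8-OH (chemoselective esterification), the primary acetate also being the preferred site if acyl migration occurred.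

Step 14
Reactants: 25 alkynyl acetate
Product: 26 [(1S,4aR,5S,6S,8R,8aS)-6,8-dihydroxy-1,4a,6-trimethyl-5-(3-methylidenepent-4-en-1-yl)decahydronaphthalen-1-yl]methyl acetate (CNP0317825.1)
Conditions: ethene (1 atm), second-generation Grubbs catalyst (H2IMes)(PCy3)Cl2Ru=CHPh (cat.), toluene, 80 °C
Reagents that add atoms: ethene, C=C
Why: Ruthenium-carbene-catalysed ethene–alkyne cross enyne metathesis converts the terminal alkyne directly into the 2-substituted buta-1,3-diene (C13=C16 and C14=C15) without affecting hydroxyls, acetate or stereocentres, which puts the sensitive diene into the molecule last.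

**Compound list**

1 | 3-ethoxy-2-methylcyclohex-2-en-1-one | CCOC1=C(C)C(=O)CCC1 | starting material
2 | 3-ethoxy-2,6-dimethylcyclohex-2-en-1-one (racemic) | CCOC1=C(C)C(=O)C(C)CC1 | intermediate
3 | 2-(2-bromoethyl)-1,3-dioxolane | BrCCC1OCCO1 | starting material
4 | [2-(1,3-dioxolan-2-yl)ethyl]magnesium bromide (forms in the flask) | Br[Mg]CCC1OCCO1 | intermediate
5 | 1-[2-(1,3-dioxolan-2-yl)ethyl]-3-ethoxy-2,6-dimethylcyclohex-2-en-1-ol (forms in the flask, as its magnesium alkoxide before work-up) | CCOC1=C(C)C(O)(CCC2OCCO2)C(C)CC1 | intermediate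
6 | 3-[2-(1,3-dioxolan-2-yl)ethyl]-2,4-dimethylcyclohex-2-en-1-one (racemic) | CC1CCC(=O)C(C)=C1CCC1OCCO1 | intermediate
7 | (R)-2,2-dimethyl-1,3-dioxolane-4-carbaldehyde | CC1(C)OC[C@H](C=O)O1 | starting material
8 | lithium 3-[2-(1,3-dioxolan-2-yl)ethyl]-2,4-dimethylcyclohexa-1,3-dien-1-olate (forms in the flask) | CC1=C(CCC2OCCO2)C(C)=C(O[Li])CC1 | intermediate
9 | (2R)-2-{(S)-[(4R)-2,2-dimethyl-1,3-dioxolan-4-yl](hydroxy)methyl}-3-[2-(1,3-dioxolan-2-yl)ethyl]-2,4-dimethylcyclohex-3-en-1-one | O=C1CCC(C)=C(CCC2OCCO2)[C@]1(C)[C@H](O)[C@H]1COC(C)(C)O1 | intermediate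
10 | 2-(diethoxyphosphoryl)propanoic acid (racemic) | CC(C(=O)O)P(=O)(OCC)OCC | starting material
11 | 2-(diethoxyphosphoryl)propanoate ester of 9 (epimers at the phosphonate carbon) | O=C1CCC(C)=C(CCC2OCCO2)[C@]1(C)[C@H](OC(=O)C(C)P(=O)(OCC)OCC)[C@H]1COC(C)(C)O1 | intermediate
12 | (1S,8aS)-1-[(4R)-2,2-dimethyl-1,3-dioxolan-4-yl]-8-[2-(1,3-dioxolan-2-yl)ethyl]-4,7,8a-trimethyl-1,5,6,8a-tetrahydro-3H-isochromen-3-one | CC1=C2CCC(C)=C(CCC3OCCO3)[C@]2(C)[C@@H]([C@H]2COC(C)(C)O2)OC1=O | intermediate
13 | (1S,8aS)-1-[(1R)-1,2-dihydroxyethyl]-8-[2-(1,3-dioxolan-2-yl)ethyl]-4,7,8a-trimethyl-1,5,6,8a-tetrahydro-3H-isochromen-3-one | CC1=C2CCC(C)=C(CCC3OCCO3)[C@]2(C)[C@@H]([C@H](O)CO)OC1=O | intermediate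
14 | (1R,8aS)-8-[2-(1,3-dioxolan-2-yl)ethyl]-1-ethenyl-4,7,8a-trimethyl-1,5,6,8a-tetrahydro-3H-isochromen-3-one (vinyl cis to the C10 methyl) | CC1=C2CCC(C)=C(CCC3OCCO3)[C@]2(C)[C@@H](C=C)OC1=O | intermediate
15 | trimethylsilyl dienyl ketene acetal of 14 with C18=C4 and C5=C6 double bonds (forms in the flask) | CC1=C(O[Si](C)(C)C)O[C@H](C=C)[C@]2(C)C1=CCC(C)=C2CCC1OCCO1 | intermediate
16 | trimethylsilyl ester of 17 (forms in the flask) | C[C@]1(C(=O)O[Si](C)(C)C)CC=C[C@]2(C)C1=CCC(C)=C2CCC1OCCO1 | intermediate
17 | (1S,4aS)-5-[2-(1,3-dioxolan-2-yl)ethyl]-1,4a,6-trimethyl-1,2,4a,7-tetrahydronaphthalene-1-carboxylic acid | C[C@]1(C(=O)O)CC=C[C@]2(C)C1=CCC(C)=C2CCC1OCCO1 | intermediate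
18 | (1S,4aS)-5-[2-(1,3-dioxolan-2-yl)ethyl]-1,4a,6-trimethyl-1,2,3,4,4a,7-hexahydronaphthalene-1-carboxylic acid | C[C@]1(C(=O)O)CCC[C@]2(C)C1=CCC(C)=C2CCC1OCCO1 | intermediate
19 | C6,C8-diboryl C18-O-boryl adduct, drawn with monomeric BH2 groups (forms in the flask) | O1CCOC1CC[C@H]1[C@]2(C)CCC[C@](C)(COB)[C@H]2[C@H](B)C[C@]1(C)B | intermediate
20 | (1S,2S,4R,4aS,5S,8aR)-1-[2-(1,3-dioxolan-2-yl)ethyl]-5-(hydroxymethyl)-2,5,8a-trimethyldecahydronaphthalene-2,4-diol | O1CCOC1CC[C@H]1[C@]2(C)CCC[C@](C)(CO)[C@H]2[C@H](O)C[C@]1(C)O | intermediate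
21 | mixed cyclic acetal: C13 carries a 2-hydroxyethoxy group and is bridged by oxygen to C8 in a tetrahydropyran fused at C8–C9, with the 6-hydroxyl and the C18 hydroxymethyl free (both C13 epimers; forms in the flask) | OCCOC1CC[C@H]2[C@]3(C)CCC[C@](C)(CO)[C@H]3[C@H](O)C[C@]2(C)O1 | intermediate
22 | 8,13-lactol: the same fused tetrahydropyran with a hydroxyl on C13 in place of the 2-hydroxyethoxy group (both C13 epimers) | OC1CC[C@H]2[C@]3(C)CCC[C@](C)(CO)[C@H]3[C@H](O)C[C@]2(C)O1 | intermediate
23 | 3-[(1S,2S,4R,4aS,5S,8aR)-2,4-dihydroxy-5-(hydroxymethyl)-2,5,8a-trimethyldecahydronaphthalen-1-yl]propanal (open-chain tautomer of 22; forms in the flask) | O=CCC[C@H]1[C@]2(C)CCC[C@](C)(CO)[C@H]2[C@H](O)C[C@]1(C)O | intermediate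
24 | (1S,2S,4R,4aS,5S,8aR)-1-(but-3-yn-1-yl)-5-(hydroxymethyl)-2,5,8a-trimethyldecahydronaphthalene-2,4-diol | C#CCC[C@H]1[C@]2(C)CCC[C@](C)(CO)[C@H]2[C@H](O)C[C@]1(C)O | intermediate
25 | [(1S,4aR,5S,6S,8R,8aS)-5-(but-3-yn-1-yl)-6,8-dihydroxy-1,4a,6-trimethyldecahydronaphthalen-1-yl]methyl acetate | C#CCC[C@H]1[C@]2(C)CCC[C@](C)(COC(C)=O)[C@H]2[C@H](O)C[C@]1(C)O | intermediate
26 | [(1S,4aR,5S,6S,8R,8aS)-6,8-dihydroxy-1,4a,6-trimethyl-5-(3-methylidenepent-4-en-1-yl)decahydronaphthalen-1-yl]methyl acetate (CNP0317825.1) | C=CC(=C)CC[C@H]1[C@]2(C)CCC[C@](C)(COC(C)=O)[C@H]2[C@H](O)C[C@]1(C)O | target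

**Summary**

Total step count: 14. Longest linear sequence: 14 steps (1 → 26); compounds 3, 7 and 10 enter as purchased building blocks.

Steps most likely to fail:

Step 8. The boat-like transition state is strained by the fused, doubly unsaturated ring B, so the rearrangement may be too slow and the ketene acetal may desilylate or decompose first. The fallback sets out from 14 and comes back at 17, replacing the pericyclic ring closure by an enolate alkylation with the same facial constraint. 9-BBN followed by NaBO3·4H2O should hydroborate only the vinyl group to the primary alcohol F1. PPh3/imidazole/I2 gives the iodide F2. LiN(SiMe3)2 in THF/DMPU deprotonates at C6, and the dienolate is alkylated at C4 by the tethered iodide (6-exo-tet), closing ring A as the bridged 2-oxabicyclo[2.2.2]octan-3-one F3. NaOMe/MeOH opens the strained lactone to the C1-hydroxy methyl ester F4. Burgess reagent removes the C1 hydroxyl by syn elimination towards C2 to give the methyl ester F5. LiOH in aqueous THF/MeOH returns acid 17.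

Step 10. Hydroboration of the tetrasubstituted C8=C9 bond may be incomplete, may place boron on C9, or may occur on the wrong face. The fallback sets out from 18 and comes back at 20. BH3·THF at 0 °C with limited reagent should reduce the acid and hydroborate only the trisubstituted C5=C6 bond, giving after oxidation the C18,C6-diol F6 with C8=C9 intact. mCPBA/NaHCO3 epoxidises the tetrasubstituted alkene on the face opposite the C10 methyl (also the face of the homoallylic 6-OH) to the epoxide F7. Cp2TiCl (trivalent titanium, made from Cp2TiCl2 and Zn) with 1,4-cyclohexadiene opens the epoxide homolytically at the more hindered C9–O bond, and the C9 radical takes up hydrogen axially, which should give 20.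

Step 3. Deprotonation may occur at C6 or at the side-chain CH2 instead of C8, the dienolate may react through its γ-carbon, or simple and facial diastereoselection may be poor.

**Further compounds**

F1 | step 8 | (1R,8aS)-8-[2-(1,3-dioxolan-2-yl)ethyl]-1-(2-hydroxyethyl)-4,7,8a-trimethyl-1,5,6,8a-tetrahydro-3H-isochromen-3-one | CC1=C2CCC(C)=C(CCC3OCCO3)[C@]2(C)[C@@H](CCO)OC1=O
F2 | step 8 | 1-(2-iodoethyl) analogue of F1 | CC1=C2CCC(C)=C(CCC3OCCO3)[C@]2(C)[C@@H](CCI)OC1=O
F3 | step 8 | bridged lactone with ring A closed (C4–C18(=O)–O–C1 bridge across ring A, C5=C6 and C8=C9 double bonds) | C[C@@]12CC[C@@H](OC1=O)[C@]3(C)C2=CCC(C)=C3CCC1OCCO1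
F4 | step 8 | methyl ester of the C1-hydroxy analogue of 18 (C1 hydroxyl on the face opposite the C10 methyl) | C[C@]1(C(=O)OC)CC[C@@H](O)[C@]2(C)C1=CCC(C)=C2CCC1OCCO1
F5 | step 8 | methyl ester of 17 | C[C@]1(C(=O)OC)CC=C[C@]2(C)C1=CCC(C)=C2CCC1OCCO1
F6 | step 10 | C18,C6-diol with the C8=C9 double bond retained | C[C@]1(CO)CCC[C@]2(C)[C@@H]1[C@H](O)CC(C)=C2CCC1OCCO1
F7 | step 10 | 8,9-epoxide of F6 (oxygen on the face opposite the C10 methyl) | C[C@]1(CO)CCC[C@]2(C)[C@@H]1[C@H](O)C[C@]3(C)O[C@]23CCC1OCCO1
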